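The plan rests on closing the lactone ring (ring B: C1, O2, C3, C4, C4a, C8a) by joining arene carbon C4a to C4. The key step exploits that C4a sits ortho to C8a, whose carboxyl carbon C1 can carry C3 and C4 as an ester of a lactamide. Bromine–metal exchange at C4a triggers a Parham-type 6-exo attack on the amide carbonyl C4 and gives the 3-methylisochromane-1,4-dione. Its precursor, the C4a bromide, comes from the para C5-OMe/C8-OH pair of ring A: oxidative dearomatisation to a quinone monoketal makes the otherwise inert C4a a Michael acceptor for bromide. Transfer hydrogenation then sets C4 cis to C3.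

Key step: step 5

Remark: atoms are numbered as in isochroman-1-one (C1 lactone carbonyl, O2, C3 with the methyl group, C4 with the acetoxy group, C4a, C5 to C8, C8a; ring A is the arene, ring B the lactone), the target is the cis (3R,4R) isomer, and (S)-N,N-dimethyllactamide is taken as a commercial material.

Step 1
Reactants: 1 2,4-dihydroxy-5-methoxybenzaldehyde; 2 geranyl bromide ((2E)-1-bromo-3,7-dimethylocta-2,6-diene)
Product: 3 4-geranyloxy-2-hydroxy-5-methoxybenzaldehyde
Conditions: KHCO3 (1.5 equiv), 2 (1.05 equiv), DMF, 40 °C
Reagents that add atoms: none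
Why: Williamson etherification: the 4-hydroxyl, para to the formyl group and not held in a hydrogen bond, is the more acidic phenol and should be alkylated selectively by the primary allylic bromide (SN2, E-olefin untouched), while the 2-hydroxyl stays chelated to the aldehyde.

Step 2
Reactants: 3 4-geranyloxy-2-hydroxy-5-methoxybenzaldehyde
Product: 4 4-geranyloxy-2-hydroxy-5-methoxybenzoic acid
Conditions: NaClO2, NaH2PO4, 2-methyl-2-butene (20 equiv), t-BuOH/THF/H2O, 0 °C to rt
Reagents that add atoms: sodium chlorite, [Na+].[O-]Cl=O
Why: Pinnick oxidation: chlorous acid adds to the aldehyde and fragments to the acid and hypochlorous acid, which the excess 2-methyl-2-butene traps before it can chlorinate ring A or the geranyl olefins.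

Step 3
Reactants: 4 4-geranyloxy-2-hydroxy-5-methoxybenzoic acid; 5 (S)-N,N-dimethyllactamide ((2S)-2-hydroxy-N,N-dimethylpropanamide)
Product: 6 (2R)-1-(dimethylamino)-1-oxopropan-2-yl 4-geranyloxy-2-hydroxy-5-methoxybenzoate
Conditions: PPh3, DIAD, THF, 0 °C to rt
Reagents that add atoms: none
Why: Mitsunobu esterification: the carboxylate of 4 displaces the oxyphosphonium of the secondary alcohol by SN2 with inversion, turning (S)-5 into the (R)-ester carbon that becomes C3, while the chelated ortho-phenol is too weakly acidic to compete.

Step 4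
Reactants: 6 (2R)-1-(dimethylamino)-1-oxopropan-2-yl 4-geranyloxy-2-hydroxy-5-methoxybenzoate
Product: 8 (2R)-1-(dimethylamino)-1-oxopropan-2-yl 2-bromo-4-geranyloxy-6-hydroxy-3-methoxybenzoate, via quinone monoketal 7 (not isolated)
Conditions: PhI(OAc)2 (1.05 equiv), MeOH, 0 °C; evaporate; LiBr (3 equiv), AcOH (2 equiv), MeCN, 0 °C to rt
Reagents that add atoms: methanol, CO (methoxy group of 7; either ketal methoxy group may be the one kept in 8); lithium bromide, [Li+].[Br-]
Why: Oxidative dearomatisation of a p-methoxyphenol by a trivalent iodine reagent (methanol enters at C5, para to the C8 oxygen) followed by 1,4-addition of bromide and loss of methanol, the quinone monoketal counterpart of the Thiele-type addition of HX to quinones: in 7 only C4a is the β-carbon of both the C8 ketone and the C1 ester, C6 being a deactivated vinylogous ester carbon, so bromine should enter at C4a, where direct electrophilic bromination (which would go to C7) cannot place it.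

Step 5
Reactants: 8 (2R)-1-(dimethylamino)-1-oxopropan-2-yl 2-bromo-4-geranyloxy-6-hydroxy-3-methoxybenzoate
Product: 12 (3R)-6-geranyloxy-8-hydroxy-5-methoxy-3-methylisochromane-1,4-dione, via aryllithium phenoxide 9 (not isolated), via arylmagnesium bromide 10 (not isolated), via magnesium hemiaminal 11 (not isolated)
Conditions: n-BuLi (2.05 equiv), THF, −100 °C; MgBr2·OEt2 (1.2 equiv), −100 to −40 °C; dilution to 0.005 M, 0 °C to rt; then 1 M HCl
Reagents that add atoms: none
Why: After deprotonation of the C8 phenol, bromine–lithium exchange at C4a should outrun attack of n-BuLi on the tertiary amide and on the phenoxide-deactivated ester at −100 °C; transmetalation gives the less basic, long-lived aryl–magnesium 10, which adds to the dimethylamide carbonyl C4 to form the C4a–C4 bond, and the hemiaminal 11 releases the C4 ketone only on acidic work-up, so no second addition can occur. The closest known reaction type is the Parham cyclisation (halogen–metal exchange followed by intramolecular acylation by a tertiary amide, as in the Bouveault ketone synthesis). Ring B closes in a 6-exo-trig mode. No stereocenter is formed: C3 comes from 5, and should it erode through enolisation of the 1,4-dione, step 6 restores it by dynamic kinetic resolution. The step needs exchange before carbonyl attack and intramolecular before intermolecular acylation: the C8 phenoxide chelates the C1 carbonyl oxygen and so turns O2 toward C4a, and because the ester must pass through its minor s-trans rotamer the aryl–magnesium is given time at 0 °C to rt under high dilution.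

Step 6
Reactants: 12 (3R)-6-geranyloxy-8-hydroxy-5-methoxy-3-methylisochromane-1,4-dione
Product: 13 (3R,4R)-6-geranyloxy-4,8-dihydroxy-5-methoxy-3-methylisochroman-1-one
Conditions: RuCl(p-cymene)[(S,S)-TsDPEN] (2 mol%), HCO2H/Et3N (5:2), DMF, 30 °C
Reagents that add atoms: none
Why: Noyori–Ikariya asymmetric transfer hydrogenation of an aryl ketone: with the (S,S) ligand the Ru–H/N–H pair should deliver hydrogen to the C4 carbonyl face that gives (4R), which is also the face anti to the C3 methyl, so the hydroxyl is set cis to the methyl, and since C3–H is enolisable any (3S) ketone should be funnelled to the same (3R,4R) alcohol by dynamic kinetic resolution; the isolated olefins, the lactone and the phenol are not touched.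

Step 7
Reactants: 13 (3R,4R)-6-geranyloxy-4,8-dihydroxy-5-methoxy-3-methylisochroman-1-one
Product: 15 (3R,4R)-4-acetoxy-6-geranyloxy-8-hydroxy-5-methoxy-3-methylisochroman-1-one (target), via diacetate 14 (not isolated)
Conditions: Ac2O (2.5 equiv), DMAP (0.1 equiv), pyridine, CH2Cl2, 0 °C to rt; then pyrrolidine (3 equiv), 0 °C
Reagents that add atoms: acetic anhydride, CC(=O)OC(C)=O
Why: Exhaustive DMAP-catalysed acetylation followed by chemoselective aminolysis: the C8 acetate, an aryl ester activated by the ortho lactone carbonyl, should be cleaved by pyrrolidine far faster than the secondary alkyl acetate at C4 or the lactone, so the C8 phenol is freed and the C4 configuration is not affected.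

Compound list
1 | 2,4-dihydroxy-5-methoxybenzaldehyde | COc1cc(C=O)c(O)cc1O | starting material
2 | geranyl bromide ((2E)-1-bromo-3,7-dimethylocta-2,6-diene) | BrC/C=C(\C)CCC=C(C)C | starting material
3 | 4-geranyloxy-2-hydroxy-5-methoxybenzaldehyde | COc1cc(C=O)c(O)cc1OC/C=C(\C)CCC=C(C)C | intermediate
4 | 4-geranyloxy-2-hydroxy-5-methoxybenzoic acid | COc1cc(C(=O)O)c(O)cc1OC/C=C(\C)CCC=C(C)C | intermediate
5 | (S)-N,N-dimethyllactamide | C[C@H](O)C(=O)N(C)C | starting material
6 | (2R)-1-(dimethylamino)-1-oxopropan-2-yl 4-geranyloxy-2-hydroxy-5-methoxybenzoate | COc1cc(C(=O)O[C@H](C)C(=O)N(C)C)c(O)cc1OC/C=C(\C)CCC=C(C)C | intermediate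
7 | quinone monoketal: (2R)-1-(dimethylamino)-1-oxopropan-2-yl 4-geranyloxy-3,3-dimethoxy-6-oxocyclohexa-1,4-diene-1-carboxylate (not isolated) | COC1(OC)C=C(C(=O)O[C@H](C)C(=O)N(C)C)C(=O)C=C1OC/C=C(\C)CCC=C(C)C | intermediate
8 | (2R)-1-(dimethylamino)-1-oxopropan-2-yl 2-bromo-4-geranyloxy-6-hydroxy-3-methoxybenzoate | COc1c(Br)c(C(=O)O[C@H](C)C(=O)N(C)C)c(O)cc1OC/C=C(\C)CCC=C(C)C | intermediate
9 | aryllithium phenoxide: 8 with lithium in place of bromine at C4a and the C8 hydroxyl as lithium phenoxide (not isolated) | [Li]c1c(OC)c(OC/C=C(\C)CCC=C(C)C)cc([O-])c1C(=O)O[C@H](C)C(=O)N(C)C.[Li+] | intermediate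
10 | arylmagnesium bromide: 9 with MgBr in place of lithium at C4a (not isolated) | Br[Mg]c1c(OC)c(OC/C=C(\C)CCC=C(C)C)cc([O-])c1C(=O)O[C@H](C)C(=O)N(C)C.[Li+] | intermediate
11 | magnesium hemiaminal: ring-closed adduct with C4 bearing OMgBr and NMe2 (not isolated) | COc1c(OC/C=C(\C)CCC=C(C)C)cc([O-])c2c1C(O[Mg]Br)(N(C)C)[C@@H](C)OC2=O.[Li+] | intermediate
12 | (3R)-6-geranyloxy-8-hydroxy-5-methoxy-3-methylisochromane-1,4-dione | COc1c(OC/C=C(\C)CCC=C(C)C)cc(O)c2c1C(=O)[C@@H](C)OC2=O | intermediate
13 | (3R,4R)-6-geranyloxy-4,8-dihydroxy-5-methoxy-3-methylisochroman-1-one | COc1c(OC/C=C(\C)CCC=C(C)C)cc(O)c2c1[C@@H](O)[C@@H](C)OC2=O | intermediate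
14 | diacetate: (3R,4R)-4,8-diacetoxy-6-geranyloxy-5-methoxy-3-methylisochroman-1-one (not isolated) | COc1c(OC/C=C(\C)CCC=C(C)C)cc(OC(C)=O)c2c1[C@@H](OC(C)=O)[C@@H](C)OC2=O | intermediate
15 | (3R,4R)-4-acetoxy-6-geranyloxy-8-hydroxy-5-methoxy-3-methylisochroman-1-one | COc1c(OC/C=C(\C)CCC=C(C)C)cc(O)c2c1[C@@H](OC(C)=O)[C@@H](C)OC2=O | target

Total step count: 7. Longest linear sequence: 7 steps (1 to 15; 2 and 5 are used as purchased).

Steps most likely to fail

Step 5. The aryl–metal may be protonated or acylated by a second molecule before the ester reaches the s-trans rotamer needed for ring closure, or the C4 alkoxide of the adduct may migrate onto C1 (ring contraction to a phthalide). The fallback sets out from 8 and returns at 12, still closing ring B through the C4a–C4 bond but with an aldehyde as electrophile. The dimethylamide of 8 would be reduced with Cp2Zr(H)Cl in THF to the aldehyde (2R)-1-oxopropan-2-yl 2-bromo-4-geranyloxy-6-hydroxy-3-methoxybenzoate F1. The ring would then be closed at high dilution by nickel-catalysed, zinc-driven reductive addition of the aryl bromide to the aldehyde (NiBr2(dme), a bipyridine ligand, Zn, DMA; CrCl2 with catalytic NiCl2 in DMF as the Nozaki–Hiyama–Kishi variant), which should give (3R)-6-geranyloxy-4,8-dihydroxy-5-methoxy-3-methylisochroman-1-one F2 as a mixture of C4 epimers. Oxidation of F2 with Dess–Martin periodinane would return the dione 12, so that step 6 still sets C4.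

Step 4. The ketal may hydrolyse to the quinone, methanol or acetate may add in place of bromide, or the geranyl group may be lost from the vinylogous ester oxygen under the acidic conditions. The fallback sets out from 6 and returns at 8, going through the quinone instead of the monoketal. Oxidative demethylation of 6 with PhI(OAc)2 in MeCN/H2O (or (NH4)2Ce(NO3)6) would give the p-quinone (2R)-1-(dimethylamino)-1-oxopropan-2-yl 4-geranyloxy-3,6-dioxocyclohexa-1,4-diene-1-carboxylate F3. Thiele-type 1,4-addition of HBr (LiBr, AcOH, MeCN) at C4a, again the β-carbon of the C8 carbonyl and the ester, should give the bromohydroquinone (2R)-1-(dimethylamino)-1-oxopropan-2-yl 2-bromo-4-geranyloxy-3,6-dihydroxybenzoate F4. The C5 hydroxyl of F4, which is not chelated, would then be methylated selectively with Me3SiCHN2 in MeOH/toluene to return 8; the C8 hydroxyl is held in a hydrogen bond to the ester carbonyl.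

Step 6. Hydride transfer to the doubly ortho-substituted ketone may be slow, facial control may be incomplete, or the product may translactonise through its C4 hydroxyl. The fallback sets out from 12 and returns at 13 with substrate control instead of catalyst control: K[BH(s-Bu)3] in THF at −78 °C should add hydride from the face anti to the C3 methyl group, as in the reduction of 2-alkyl-1-tetralones, to give the cis alcohol 13 directly. This variant cannot correct any loss of configuration at C3, so it would be used on dione 12 taken straight from a cold acidic quench.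

Further compounds
F1 | step 5 | (2R)-1-oxopropan-2-yl 2-bromo-4-geranyloxy-6-hydroxy-3-methoxybenzoate | COc1c(Br)c(C(=O)O[C@H](C)C=O)c(O)cc1OC/C=C(\C)CCC=C(C)C
F2 | step 5 | (3R)-6-geranyloxy-4,8-dihydroxy-5-methoxy-3-methylisochroman-1-one, both C4 epimers | COc1c(OC/C=C(\C)CCC=C(C)C)cc(O)c2c1C(O)[C@@H](C)OC2=O
F3 | step 4 | (2R)-1-(dimethylamino)-1-oxopropan-2-yl 4-geranyloxy-3,6-dioxocyclohexa-1,4-diene-1-carboxylate | O=C1C=C(OC/C=C(\C)CCC=C(C)C)C(=O)C=C1C(=O)O[C@H](C)C(=O)N(C)C
F4 | step 4 | (2R)-1-(dimethylamino)-1-oxopropan-2-yl 2-bromo-4-geranyloxy-3,6-dihydroxybenzoate | Oc1c(Br)c(C(=O)O[C@H](C)C(=O)N(C)C)c(O)cc1OC/C=C(\C)CCC=C(C)C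
F0 | step 6 | none | none
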